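(Its constants are assumed; the run is a simulation.)

Start from 327%: that is the most the transfer step can deliver by 3.0 d into a solution kept empty, in percent of the starting material charged, and it is more than the charge asks for. So plan the next run around what else the gas does.

    gas phase ⇌ dissolved gas, rate k1*(csat - [dissolved gas]) (k1 = 0.454 h⁻¹, csat = 200 mM)
    starting material + dissolved gas + catalyst → catalyst + target (k2 = 48.4 M⁻² h⁻¹)
    crystals ⇌ target, rate k3*(cs3 - [target]) while solid is left; crystals form when [target] > cs3 (cs3 = 0.053 M, k3 = 21.6 h⁻¹)
    dissolved gas + target → over-reaction product (k4 = 0.259 M⁻¹ h⁻¹)

starting material 2.0 M; gas phase 200 mM (held); catalyst 10 mM; time 3.0 d

- for target the crystals are counted in
- as a solid, counted per litre of solution: crystals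
- at the start none of the gas is dissolved
- run time (flask): 3.0 d

- amount of target and crystals together at 3.0 d, in percent of the starting material charged
- the change that raises the amount of target and crystals together at 3.0 d, in percent of the starting material charged most ("none" if none brings more than 2 percentage points) (south-east / south / north / north-east / none)
- amount of target and crystals together at 3.0 d, in percent of the starting material charged, after south

- south-east: doubling the amount of catalyst, all else as stated
- south: doubling the dissolution coefficient of step 3, all else as stated
- north: doubling the saturation concentration of gas phase, all else as stated
- north-east: doubling the solubility in step 3, all else as stated

Decide what to charge by freezing what hardly moves. The charge of 2.0 M stands far above the solubility of 0.053 M, so crystals will form. The crystal step answers within 2.78 min, far shorter than the run, so while crystals stand, c(target) stays near the solubility. The over-reaction step is then pseudo-first-order in dissolved gas. Now put c(dissolved gas) at its saturation value and multiply the rate constant of the over-reaction step by the solubility, the saturation concentration and the run time. This product is the over-reaction allowance, 0.198 M, or 9.88% of this charge.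

Reckon the amount asked at 90.1% or a little above, less any starting material left. The margin is there because the catalysed step takes dissolved gas with a half-life of 0.72 h at the charge, shorter than the 1.53 h of the transfer step, so c(dissolved gas) stays below saturation while starting material lasts. North and north-east each double the allowance to 19.8%, so leave both out. The amount of catalyst and the dissolution coefficient do not stand in it, so expect neither south-east nor south to gain more than 2 percentage points. Run the recipe as stated.

The forecast gives 92.3%, 92.4% after south, and none as the best change, holding that “over-reaction costs about 7% of the charge”. Its amount is higher than mine.

The simulation gives 92.4%, 92.5% after south, and none as the best change. In the flask at 0.840 d, the catalysed step uses dissolved gas 33 times faster than the over-reaction step, but at 3.00 d its half-life of 2.7 d is longer than the 2.1 d of the over-reaction step, and the 6.50% of over-reaction product then standing is 0.130 M, less than the allowance. The neighbour flask with 0.50 M of starting material has the same allowance, now 39.6% of its charge, and at 3.00 d it holds 34.1% of over-reaction product.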